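**Retrosynthetic overview**
- Last step: one hydrogenolysis removes four benzyl groups (two outer phenol ethers, two side-chain ethers) from a tetra-O-benzyl precursor.
- The acetate/3-phenylpropanoate pair is put on a free catechol that is unmasked from a methylenedioxy group; this dioxole keeps the two adjacent oxygen pairs of the central ring distinct while the two (R)-3-(benzyloxy)butanoates (from methyl (R)-3-hydroxybutanoate) are attached to the other pair.
- Both biaryl C–C bonds come from one visible-light twofold C–H arylation of the sesamol-derived ortho-quinone with the diazonium ion made in the flask from 4-(benzyloxy)aniline.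
- Ring order: no ring is built. The central ring (sesamol) and both outer rings (the aniline) are bought; the bought dioxole ring is opened late.

Assumption: the side-chain stereocentres in the target SMILES are read as (R), matching commercial methyl (R)-3-hydroxybutanoate; sesamol, 4-(benzyloxy)aniline and 3-phenylpropanoyl chloride are taken as commercial.

**Route**

Step 1
Reactants: 1 methyl (R)-3-hydroxybutanoate
Product: 2 methyl (R)-3-(benzyloxy)butanoate
Conditions: BnOC(=NH)CCl3 (1.4 equiv), TfOH (5 mol %), cyclohexane/CH2Cl2 2:1, 0 °C → 20 °C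
Reagents that add atoms: benzyl 2,2,2-trichloroacetimidate, ClC(Cl)(Cl)C(=N)OCc1ccccc1
Why: Acid-catalysed trichloroacetimidate O-benzylation etherifies the secondary alcohol without base, so no retro-aldol or β-elimination occurs, and the C3–O bond is never broken, so the bought (R) centre is retained.

Step 2
Reactants: 2 methyl (R)-3-(benzyloxy)butanoate
Product: 3 (R)-3-(benzyloxy)butanoic acid
Conditions: LiOH·H2O (1.5 equiv), THF/H2O 3:1, 0 °C → 20 °C; then 1 M HCl
Reagents that add atoms: lithium hydroxide, [Li+].[OH-]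
Why: Ester saponification; the stereocentre is β to the carbonyl and carries no acidic hydrogen, so it cannot epimerise, and the low temperature suppresses loss of benzyl alcohol by elimination.

Step 3
Reactants: 4 sesamol (1,3-benzodioxol-5-ol)
Product: 5 1,3-benzodioxole-5,6-dione
Conditions: IBX (1.1 equiv), DMF, 20 °C, dark
Reagents that add atoms: 2-iodoxybenzoic acid (IBX), OI1(=O)OC(=O)c2ccccc12
Why: Ortho-selective phenol oxidation with IBX (aryloxy-iodane formation, intramolecular oxygen transfer to the free ortho carbon C6, collapse to the ortho-quinone) gives the 4,5-dioxygenated quinone, which is stabilised as a vinylogous ester.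

Step 4
Reactants: 5 1,3-benzodioxole-5,6-dione; 6 4-(benzyloxy)aniline (3.0 equiv)
Product: 10 4,7-bis[4-(benzyloxy)phenyl]-1,3-benzodioxole-5,6-diol, via 4-(benzyloxy)benzenediazonium tetrafluoroborate 7 (not isolated), via monoaryl ortho-quinone 8 (not isolated), via diaryl ortho-quinone 9 (not isolated)
Conditions: 6, t-BuONO (3.3 equiv), HBF4·OEt2 (3.3 equiv), MeCN, 0 °C, 30 min; then 5, Ru(bpy)3(PF6)2 (2 mol %), 4 Å MS, MeCN, blue LEDs (455 nm), 20 °C, Ar; then aq. Na2S2O4, EtOAc
Reagents that add atoms: none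
Why: Proposed new method: a twofold visible-light photoredox Meerwein-type C–H arylation of an alkoxy-substituted ortho-quinone, in which photoexcited Ru(bpy)3(PF6)2 transfers one electron to diazonium ion 7, which loses N2 to give the 4-(benzyloxy)phenyl radical; this radical adds to the only C–H carbons of 5 (C4 and C7, each α to a carbonyl and β to an acetal oxygen) to give an oxygen-stabilised, carbonyl-conjugated radical that is oxidised by the oxidised photocatalyst (or by a further diazonium ion in a chain) and loses a proton to restore the quinone (first 8, then 9), and dithionite then reduces 9 to catechol 10; the closest known reaction type is the photoredox and classical thermal Meerwein arylation of 1,4-benzoquinones with arenediazonium salts, not yet shown on ortho-quinones or twofold on a 4,5-dioxygenated one; no stereocentre is formed.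

Step 5
Reactants: 10 4,7-bis[4-(benzyloxy)phenyl]-1,3-benzodioxole-5,6-diol; 3 (R)-3-(benzyloxy)butanoic acid (2.6 equiv)
Product: 11 4,7-bis[4-(benzyloxy)phenyl]-1,3-benzodioxole-5,6-diyl bis[(R)-3-(benzyloxy)butanoate]
Conditions: DCC (3.0 equiv), DMAP (0.5 equiv), CH2Cl2, 0 °C → 20 °C, Ar
Reagents that add atoms: none
Why: Steglich esterification acylates both catechol hydroxyls with the same acid, so no selectivity is needed, and the mild carbodiimide/DMAP conditions leave the β-benzyloxy (R) centres untouched.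

Step 6
Reactants: 11 4,7-bis[4-(benzyloxy)phenyl]-1,3-benzodioxole-5,6-diyl bis[(R)-3-(benzyloxy)butanoate]
Product: 14 3,6-bis[4-(benzyloxy)phenyl]-4,5-dihydroxy-1,2-phenylene bis[(R)-3-(benzyloxy)butanoate], via 2-acetoxy-1,3-benzodioxole ortho ester 12 (not isolated), via catechol monoformate 13 (not isolated)
Conditions: Pb(OAc)4 (2.0 equiv), benzene, 80 °C; then AcOH/THF/H2O 3:1:1, 40 °C
Reagents that add atoms: none
Why: Oxidative demethylenation, in which Pb(OAc)4 acetoxylates the doubly oxygen-activated acetal C–H to ortho ester 12, which hydrolyses in aqueous acetic acid through aryl formate 13 to the catechol; the aryl esters and benzyl ethers are inert, and because each new OH is flanked by an aryl-bearing carbon and the other OH, no acyl migration can scramble the ester pattern.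

Step 7
Reactants: 14 3,6-bis[4-(benzyloxy)phenyl]-4,5-dihydroxy-1,2-phenylene bis[(R)-3-(benzyloxy)butanoate]; 15 3-phenylpropanoyl chloride (1.0 equiv)
Product: 17 4-acetoxy-3,6-bis[4-(benzyloxy)phenyl]-5-(3-phenylpropanoyloxy)-1,2-phenylene bis[(R)-3-(benzyloxy)butanoate] (tetra-O-benzyl curtisian V), via mono(3-phenylpropanoate) 16 (not isolated)
Conditions: 15, pyridine/CH2Cl2 1:4, −40 °C → 0 °C; then Ac2O (5 equiv), DMAP (0.1 equiv), 20 °C
Reagents that add atoms: acetic anhydride, CC(=O)OC(C)=O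
Why: Sequential O-acylation (acid chloride/pyridine, then DMAP-catalysed acetylation); the two hydroxyls of 14 are homotopic (C2 axis), so mono-acylation gives the single compound 16, whose remaining OH is more hindered and less nucleophilic and is then capped with the different acyl group in the same flask.

Step 8
Reactants: 17 tetra-O-benzyl curtisian V
Product: 18 Curtisian V
Conditions: H2 (1 atm), Pd(OH)2/C, EtOAc/THF 1:1, 20 °C
Reagents that add atoms: none
Why: Catalytic hydrogenolysis cleaves all four benzyl ethers at the benzylic C–O bond, leaving the aryl esters, the arenes and both (R) carbinol centres untouched.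

**Compound list**

1 | methyl (R)-3-hydroxybutanoate | C[C@@H](O)CC(=O)OC | starting material
2 | methyl (R)-3-(benzyloxy)butanoate | C[C@@H](OCc1ccccc1)CC(=O)OC | intermediate
3 | (R)-3-(benzyloxy)butanoic acid | C[C@@H](OCc1ccccc1)CC(=O)O | intermediate
4 | sesamol (1,3-benzodioxol-5-ol) | Oc1ccc2OCOc2c1 | starting material
5 | 1,3-benzodioxole-5,6-dione | O=C1C=C2OCOC2=CC1=O | intermediate
6 | 4-(benzyloxy)aniline | Nc1ccc(OCc2ccccc2)cc1 | starting material
7 | 4-(benzyloxy)benzenediazonium tetrafluoroborate | N#[N+]c1ccc(OCc2ccccc2)cc1.F[B-](F)(F)F | intermediate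
8 | 4-[4-(benzyloxy)phenyl]-1,3-benzodioxole-5,6-dione | O=C1C=C2OCOC2=C(c2ccc(OCc3ccccc3)cc2)C1=O | intermediate
9 | 4,7-bis[4-(benzyloxy)phenyl]-1,3-benzodioxole-5,6-dione | O=C1C(c2ccc(OCc3ccccc3)cc2)=C2OCOC2=C(c2ccc(OCc3ccccc3)cc2)C1=O | intermediate
10 | 4,7-bis[4-(benzyloxy)phenyl]-1,3-benzodioxole-5,6-diol | Oc1c(O)c(-c2ccc(OCc3ccccc3)cc2)c2OCOc2c1-c1ccc(OCc2ccccc2)cc1 | intermediate
11 | 4,7-bis[4-(benzyloxy)phenyl]-1,3-benzodioxole-5,6-diyl bis[(R)-3-(benzyloxy)butanoate] | C[C@@H](OCc1ccccc1)CC(=O)Oc1c(OC(=O)C[C@@H](C)OCc2ccccc2)c(-c2ccc(OCc3ccccc3)cc2)c2OCOc2c1-c1ccc(OCc2ccccc2)cc1 | intermediate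
12 | 2-acetoxy-4,7-bis[4-(benzyloxy)phenyl]-1,3-benzodioxole-5,6-diyl bis[(R)-3-(benzyloxy)butanoate] | C[C@@H](OCc1ccccc1)CC(=O)Oc1c(OC(=O)C[C@@H](C)OCc2ccccc2)c(-c2ccc(OCc3ccccc3)cc2)c2OC(OC(C)=O)Oc2c1-c1ccc(OCc2ccccc2)cc1 | intermediate
13 | 3,6-bis[4-(benzyloxy)phenyl]-4-(formyloxy)-5-hydroxy-1,2-phenylene bis[(R)-3-(benzyloxy)butanoate] | C[C@@H](OCc1ccccc1)CC(=O)Oc1c(OC(=O)C[C@@H](C)OCc2ccccc2)c(-c2ccc(OCc3ccccc3)cc2)c(OC=O)c(O)c1-c1ccc(OCc2ccccc2)cc1 | intermediate
14 | 3,6-bis[4-(benzyloxy)phenyl]-4,5-dihydroxy-1,2-phenylene bis[(R)-3-(benzyloxy)butanoate] | C[C@@H](OCc1ccccc1)CC(=O)Oc1c(OC(=O)C[C@@H](C)OCc2ccccc2)c(-c2ccc(OCc3ccccc3)cc2)c(O)c(O)c1-c1ccc(OCc2ccccc2)cc1 | intermediate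
15 | 3-phenylpropanoyl chloride | O=C(Cl)CCc1ccccc1 | starting material
16 | 3,6-bis[4-(benzyloxy)phenyl]-4-hydroxy-5-(3-phenylpropanoyloxy)-1,2-phenylene bis[(R)-3-(benzyloxy)butanoate] | C[C@@H](OCc1ccccc1)CC(=O)Oc1c(OC(=O)C[C@@H](C)OCc2ccccc2)c(-c2ccc(OCc3ccccc3)cc2)c(OC(=O)CCc2ccccc2)c(O)c1-c1ccc(OCc2ccccc2)cc1 | intermediate
17 | 4-acetoxy-3,6-bis[4-(benzyloxy)phenyl]-5-(3-phenylpropanoyloxy)-1,2-phenylene bis[(R)-3-(benzyloxy)butanoate] (tetra-O-benzyl curtisian V) | CC(=O)Oc1c(OC(=O)CCc2ccccc2)c(-c2ccc(OCc3ccccc3)cc2)c(OC(=O)C[C@@H](C)OCc2ccccc2)c(OC(=O)C[C@@H](C)OCc2ccccc2)c1-c1ccc(OCc2ccccc2)cc1 | intermediate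
18 | Curtisian V: 4-acetoxy-3,6-bis(4-hydroxyphenyl)-5-(3-phenylpropanoyloxy)-1,2-phenylene bis[(R)-3-hydroxybutanoate] | CC(=O)Oc1c(OC(=O)CCc2ccccc2)c(-c2ccc(O)cc2)c(OC(=O)C[C@@H](C)O)c(OC(=O)C[C@@H](C)O)c1-c1ccc(O)cc1 | target

**Totals**

Total step count: 8.
Longest linear sequence: 6 steps (steps 3 to 8, sesamol 4 to 18; the side-chain branch through steps 1, 2, 5, 6, 7, 8 is also 6).

**Three steps most likely to fail**

Step 4 (the proposed new photochemical twofold arylation). Likely failures are a stalled second arylation, photodecomposition of the ortho-quinone, hydrogen abstraction from the OCH2O group, and acid hydrolysis of the vinylogous acetal by the water formed in the diazotisation. The fallback uses known chemistry, sets out from 5 and comes back at 10. Quinone 5 is reduced with aqueous Na2S2O4 to 1,3-benzodioxole-5,6-diol F1. This is protected with MOMCl and i-Pr2NEt as 5,6-bis(methoxymethoxy)-1,3-benzodioxole F2. NBS in MeCN brominates the two remaining ring positions to give 4,7-dibromo-5,6-bis(methoxymethoxy)-1,3-benzodioxole F3. A twofold Suzuki–Miyaura coupling with bought 4-(benzyloxy)phenylboronic acid (Pd(OAc)2, SPhos, K3PO4, toluene/H2O, 90 °C) gives 4,7-bis[4-(benzyloxy)phenyl]-5,6-bis(methoxymethoxy)-1,3-benzodioxole F4. HCl in MeOH/THF removes the MOM ethers and returns catechol 10.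

Step 6 (oxidative demethylenation). Pb(OAc)4 may be sluggish on the ester-bearing ring or may attack the benzylic ether positions. The fallback replaces the methylene acetal by a fluoride-labile silylene; it sets out from 10 and comes back at 14. Catechol 10 is re-oxidised with Ag2O to quinone 9, whose vinylogous acetal is hydrolysed with aqueous NaOH (loss of formaldehyde) to 2,5-bis[4-(benzyloxy)phenyl]-3,6-dihydroxy-1,4-benzoquinone F5. Na2S2O4 reduces this to 3,6-bis[4-(benzyloxy)phenyl]benzene-1,2,4,5-tetraol F6. One equivalent of t-Bu2Si(OTf)2 with 2,6-lutidine bridges one adjacent pair (statistical; separated from bis-silylene and recovered tetraol) to give 4,7-bis[4-(benzyloxy)phenyl]-2,2-di-tert-butyl-1,3,2-benzodioxasilole-5,6-diol F7. Acylation with acid 3 (DCC, DMAP) gives 4,7-bis[4-(benzyloxy)phenyl]-2,2-di-tert-butyl-1,3,2-benzodioxasilole-5,6-diyl bis[(R)-3-(benzyloxy)butanoate] F8. HF·pyridine in THF removes the silylene and gives 14.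

Step 7 (one-flask mixed diacylation). The mono-acylation may give a statistical mixture with the bis(3-phenylpropanoate) and, after acetylation, the bis-acetate, which are hard to separate. The fallback makes the mono-ester through a cyclic ortho ester; it sets out from 14 and comes back at 17. Catechol 14 with MeC(OMe)3 and catalytic PPTS gives 4,7-bis[4-(benzyloxy)phenyl]-2-methoxy-2-methyl-1,3-benzodioxole-5,6-diyl bis[(R)-3-(benzyloxy)butanoate] F9. Mild aqueous acetic acid opens it to the mono-acetate only, 4-acetoxy-3,6-bis[4-(benzyloxy)phenyl]-5-hydroxy-1,2-phenylene bis[(R)-3-(benzyloxy)butanoate] F10. Acylation of the remaining hydroxyl with 15 (pyridine, DMAP) gives 17.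

**Further compounds**

F1 | step 4 | 1,3-benzodioxole-5,6-diol | Oc1cc2OCOc2cc1O
F2 | step 4 | 5,6-bis(methoxymethoxy)-1,3-benzodioxole | COCOc1cc2OCOc2cc1OCOC
F3 | step 4 | 4,7-dibromo-5,6-bis(methoxymethoxy)-1,3-benzodioxole | COCOc1c(Br)c2OCOc2c(Br)c1OCOC
F4 | step 4 | 4,7-bis[4-(benzyloxy)phenyl]-5,6-bis(methoxymethoxy)-1,3-benzodioxole | COCOc1c(-c2ccc(OCc3ccccc3)cc2)c2OCOc2c(-c2ccc(OCc3ccccc3)cc2)c1OCOC
F5 | step 6 | 2,5-bis[4-(benzyloxy)phenyl]-3,6-dihydroxy-1,4-benzoquinone | O=C1C(O)=C(c2ccc(OCc3ccccc3)cc2)C(=O)C(O)=C1c1ccc(OCc2ccccc2)cc1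
F6 | step 6 | 3,6-bis[4-(benzyloxy)phenyl]benzene-1,2,4,5-tetraol | Oc1c(O)c(-c2ccc(OCc3ccccc3)cc2)c(O)c(O)c1-c1ccc(OCc2ccccc2)cc1
F7 | step 6 | 4,7-bis[4-(benzyloxy)phenyl]-2,2-di-tert-butyl-1,3,2-benzodioxasilole-5,6-diol | Oc1c(O)c(-c2ccc(OCc3ccccc3)cc2)c2O[Si](C(C)(C)C)(C(C)(C)C)Oc2c1-c1ccc(OCc2ccccc2)cc1
F8 | step 6 | 4,7-bis[4-(benzyloxy)phenyl]-2,2-di-tert-butyl-1,3,2-benzodioxasilole-5,6-diyl bis[(R)-3-(benzyloxy)butanoate] | C[C@@H](OCc1ccccc1)CC(=O)Oc1c(OC(=O)C[C@@H](C)OCc2ccccc2)c(-c2ccc(OCc3ccccc3)cc2)c2O[Si](C(C)(C)C)(C(C)(C)C)Oc2c1-c1ccc(OCc2ccccc2)cc1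
F9 | step 7 | 4,7-bis[4-(benzyloxy)phenyl]-2-methoxy-2-methyl-1,3-benzodioxole-5,6-diyl bis[(R)-3-(benzyloxy)butanoate] | C[C@@H](OCc1ccccc1)CC(=O)Oc1c(OC(=O)C[C@@H](C)OCc2ccccc2)c(-c2ccc(OCc3ccccc3)cc2)c2OC(C)(OC)Oc2c1-c1ccc(OCc2ccccc2)cc1
F10 | step 7 | 4-acetoxy-3,6-bis[4-(benzyloxy)phenyl]-5-hydroxy-1,2-phenylene bis[(R)-3-(benzyloxy)butanoate] | C[C@@H](OCc1ccccc1)CC(=O)Oc1c(OC(=O)C[C@@H](C)OCc2ccccc2)c(-c2ccc(OCc3ccccc3)cc2)c(OC(C)=O)c(O)c1-c1ccc(OCc2ccccc2)cc1
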